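## The problem

Compound 16 is the target: two 2,3-trans flavan-3-ol units, the upper one (rings A, B, C; unprimed locants) bonded through its benzylic C4 to C6' of the lower one (benzo ring D, aryl ring E, pyran ring F; primed locants). The bond ends on the ring D carbon between the phenolic oxygens on C5' and C7' and para to O1'. A flavan-4-yl cation attacks an intact 5,7-dioxygenated flavan mostly at C8', so the 4→6 constitution has to be built in and cannot be left to selectivity. Of the five stereocentres, C2 and C3 can come from the chiral pool, and C3 can direct C4, because attack anti to the C3 oxygen gives the 3,4-trans, 4α arrangement, which is also the all-equatorial one. C2' and C3' are separated from these centres by ring D and must be set by a reagent or catalyst. The C4–C6' bond re-ionises in acid, rings B and E are pyrogallols that oxidise in air once free, and the benzylic C2–O1 and C2'–O1' bonds limit the reducing conditions that can be used, so the ten phenols are best carried as benzyl ethers and released last under neutral conditions. The enabling feature is C2', a benzylic ether carbon bonded to O1' of the electron-rich ring D. While a C3'=C4' double bond is present, ring F is a 2H-chromene whose O1'–C2' bond can open to an ortho-quinone methide and close again, which erases and re-forms C2'; once the alkene is consumed, C2' is fixed. A chiral catalyst that functionalises C3'=C4' anti to ring E can therefore take one C2' epimer while the other is fed back, setting C2' and C3' together.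

## Retrosynthesis

**16 from 15.** The ten aryl O–benzyl bonds are cut last. Hydrogenolysis is neutral and leaves nothing but a volatile hydrocarbon beside the air-sensitive dodecahydroxy compound. The forward step must spare the two benzylic ring C–O bonds and the doubly benzylic C4–C6' bond.

**15 from 14.** The C3'–O bond is traced back to a C3'–B bond. Oxidation of a secondary alkylboronate goes with retention, so all stereochemistry is already decided in 14, and the oxidant only has to be mild towards four electron-rich rings.

**14 from 12 and 13.** The C3'–B and C4'–H bonds are removed, which leaves the lower flav-3-ene 12 as a mixture of both C2' epimers and the diboron 13. Hydroboration of 12 with an achiral borane would also give the 2',3'-trans relation, but it would fix whichever C2' configuration each molecule happens to have. A chiral copper boryl can choose the alkene face, and since boron must enter anti to ring E it thereby chooses the C2' epimer. The forward reaction must do this faster on one epimer than on the other while the two epimers of 12 exchange through ring opening at O1'–C2' to the valence isomer 11 and reclosure. The precursor is simpler by two stereocentres and needs no control of C2' when it is made.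

**12 from 8 and 10.** Ring F is opened at O1'–C2' and the C4a'–C4' bond is cut. This leads to phenol 8, whose hydroxyl is para to the flavanyl carbon, and the cinnamaldehyde 10. Both carbons ortho to that hydroxyl are equivalent, so the condensation can only give the 4→6 skeleton. A neighbouring cut that attaches a finished lower flavan would have to distinguish C6' from C8'. The forward reaction must join the ortho carbon to the aldehyde carbon (not the β-carbon) and close the resulting dienone 11 by oxa-6π electrocyclisation.

**10 from 9.** The C=C bond of the enal is cut by a two-carbon Wittig homologation of the commercial aldehyde 9.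

**8 from 5 (through 7 and 6).** The two flanking benzyl ethers and the free para hydroxyl are traced back to the triol 5 by a silyl relay. The para hydroxyl is the only unhindered one and takes a bulky silyl group (6), the flanking phenols are benzylated (7), and fluoride frees the para phenol (8). The C3 hydroxyl is left free throughout. It is too hindered and too weakly acidic to interfere, and leaving it saves a protection step.

**5 from 3 and 4.** The C4–aryl bond is cut to the flavan-3,4-diol 3 and phloroglucinol 4. All three ring carbons of 4 are equivalent, so a single constitution results. C4 is set by the neighbouring C3 oxygen. The forward reaction is the classical acid-promoted leucoanthocyanidin–phloroglucinol condensation, run with excess 4 to prevent a second alkylation.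

**3 from 1 (through 2).** The C4–H bond and the five phenolic benzyl ethers are removed. This returns (2R,3R)-dihydromyricetin 1, which supplies C2 and C3 with the required trans relation.

## Roads not taken

**Alternative 1:** The cut is C4–C4a of the upper unit, with ring C closed last on a symmetric 3,5-bis(benzyloxy)phenyl ether. In the forward step Ph3PAuNTf2 activates the alkyne of the aryl propargyl ether A1, and an ortho carbon of ring A attacks the alkyne carbon that bears ring D (6-endo hydroarylation) to give the flav-3-ene A2 with C2 in place.

- Merits: ring A is symmetric, so the closure is regiochemically unambiguous. The interflavan bond is made as an aryl–alkyne bond and not through a cation. The lower unit enters complete with both stereocentres. The reaction type is known.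
- Weak points for this target:
  - The alkyne must sit on C6' of a finished flavan, and electrophilic halogenation of 5,7-dialkoxyflavans prefers C8', so the constitutional problem returns one stage earlier.
  - The attacked alkyne carbon carries an aryl group with two ortho benzyloxy substituents, so the new bond forms at a very congested centre.
  - The C2–O bond of A1 is both propargylic and benzylic to a trialkoxyphenyl ring. A π-acid can ionise it, with loss of the C2 configuration or Meyer–Schuster-type diversion.
  - A2 still lacks C3 and C4. These would have to come from hydroboration of a trisubstituted C3=C4 bond next to a 2,6-disubstituted aryl group.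
- Comparison: alternative 1 is better in convergence and in needing no unprecedented reaction. The chosen plan sets against it a constitution fixed by the symmetry of 4, an upper unit whose three centres come from 1 and one classical coupling, and a single uncertain step (step 9) that has a known non-dynamic version behind it.

**Alternative 2:** The cut is C2'=C3' of ring F. In the forward step the second-generation Grubbs catalyst joins the 1-arylvinyl ether on O1' and the allyl group on C4a' of the diene A3, with loss of ethene, to give the 4H-chromene A4.

- Merits: the metathesis is a known catalytic reaction. Ring E arrives as a gallate ester. The allyl group can be placed on C4a' by Claisen rearrangement at the same para oxygen as in 8, so the constitution is as secure as in the chosen plan.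
- Weak points for this target:
  - A4 has no stereocentre in ring F and offers no way to create one selectively. It is a trisubstituted cyclic enol ether. Its hydroboration would give the 2',3'-trans alcohol by syn addition, but the face is chosen neither by the remote upper unit nor reliably by a chiral borane, so a mixture of lower-unit diastereomers is expected.
  - A3 and A4 are acid-labile enol ethers.
  - Allylation, Claisen rearrangement, esterification, methylenation of a hindered aryl ester with Cp2TiMe2 and metathesis take four to five steps, where the chosen plan needs two (steps 7 and 8).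
- Comparison: alternative 2 equals the chosen plan in fixing the constitution and is better in that every step is a known type. It postpones the stereochemical problem instead of solving it. Chromene 12 differs from A4 only in the position of the double bond, and that difference supplies an epimerisable C2' and a styrene-type alkene for copper catalysis.

**Alternative 3:** The cut is C3–O and C2–H of the upper ring C. In the forward step BH3·SMe2 adds across C2=C3 of the 4-aryl-4H-chromene A5 on the face anti to ring D, and oxidation gives A6 with C2 and C3 relayed from C4.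

- Merits: one catalytically made stereocentre controls two more through a strong steric bias. Syn addition gives exactly the 2,3-trans-3,4-trans array. Hydroboration of flav-2-enes is known. No chiral pool is needed for the upper unit.
- Weak points for this target:
  - A5 must be made with C4 already enantiopure and carrying the complete lower unit. This needs a metal or halogen on C6' of a finished flavan (the regiochemical problem of alternative 1) and an enantioselective C–C bond formation at a centre flanked by four ortho substituents.
  - A5 is a doubly benzylic enol ether that can lose the C4 hydrogen by aromatisation or 1,3-shift, which would erase the only controlling centre.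
  - C2' and C3' still have to be supplied separately.
- Comparison: for the upper unit the stereochemical logic of alternative 3 is at least as elegant, and its key step is known chemistry, which the chosen plan cannot claim. The chosen plan buys C2 and C3 with 1 and gets C4 in one classical step, so the effort of asymmetric catalysis goes to the lower unit, where none of the plans has substrate control.

Key step: step 9

Assumption: the target is read as (2R,3S,4R)-upper and (2'R,3'S)-lower, i.e. 2,3-trans-3,4-trans (4α) gallocatechin linked to C6' of gallocatechin. The descriptor at C4 changes with the protecting groups while the geometry stays the same, so "4α" is used in names.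

Assumption: (R,R)-Ph-BPE is taken to be the ligand enantiomer that delivers boron to the C3' face leading to 14. If the sense of induction is the reverse, the (S,S)-ligand takes its place.

Assumption: diol 3 is drawn as its expected major 3,4-trans epimer. Any 3,4-cis epimer is carried along, since both ionise to the same cation in step 3.

Assumption: in step 9 both new bonds are formed on the closed chromene 12. Dienone 11, which step 8 forms and consumes, reappears there only as the ring-opened valence isomer of the reactant, in the side equilibrium that exchanges its C2' epimers. It is not converted into 14 directly and is treated in that step as part of reactant 12.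

## Route

Step 1
Reactants: 1 (2R,3R)-dihydromyricetin
Product: 2 (2R,3R)-5,7-bis(benzyloxy)-3-hydroxy-2-[3,4,5-tris(benzyloxy)phenyl]chroman-4-one
Conditions: BnBr (5.5 equiv), K2CO3, DMF, rt, Ar
Reagents that add atoms: benzyl bromide, BrCc1ccccc1
Why: Williamson benzylation of the five phenols with a carbonate base that leaves the C3 alcohol alone; no bond to C2 or C3 is touched, and ambient temperature under argon avoids chalcone-type ring opening and aerial dehydrogenation of the dihydroflavonol.

Step 2
Reactants: 2 (2R,3R)-5,7-bis(benzyloxy)-3-hydroxy-2-[3,4,5-tris(benzyloxy)phenyl]chroman-4-one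
Product: 3 (2R,3S,4R)-5,7-bis(benzyloxy)-2-[3,4,5-tris(benzyloxy)phenyl]chromane-3,4-diol
Conditions: NaBH4, THF–EtOH, 0 °C to rt
Reagents that add atoms: none
Why: Borohydride reduction of the aryl ketone; axial hydride delivery should give mainly the all-equatorial 3,4-trans diol, and the C4 configuration is of no consequence because C4 is ionised in the next step.

Step 3
Reactants: 3 (2R,3S,4R)-5,7-bis(benzyloxy)-2-[3,4,5-tris(benzyloxy)phenyl]chromane-3,4-diol; 4 phloroglucinol
Product: 5 2-{(2R,3S,4R)-5,7-bis(benzyloxy)-3-hydroxy-2-[3,4,5-tris(benzyloxy)phenyl]chroman-4-yl}benzene-1,3,5-triol (penta-O-benzylgallocatechin-(4α→2)-phloroglucinol)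
Conditions: 4 (5 equiv), BF3·OEt2 (0.2 equiv), THF, 0 °C to rt
Reagents that add atoms: none
Why: Acid-catalysed Friedel–Crafts condensation through the flavan-4-yl cation stabilised by ring A and O1 (the leucoanthocyanidin–phloroglucinol coupling); the nucleophile enters anti to the C3 hydroxyl to give the 3,4-trans (4α), all-equatorial product, which is also favoured if the bond re-ionises. The three carbons of 4 are equivalent, so one constitution forms, and the excess of 4 suppresses a second alkylation.

Step 4
Reactants: 5 penta-O-benzylgallocatechin-(4α→2)-phloroglucinol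
Product: 6 2-{(2R,3S,4R)-5,7-bis(benzyloxy)-3-hydroxy-2-[3,4,5-tris(benzyloxy)phenyl]chroman-4-yl}-5-[(triisopropylsilyl)oxy]benzene-1,3-diol (silyl group on the hydroxyl para to the flavanyl carbon)
Conditions: TIPSCl (1.05 equiv), imidazole, DMF, −20 to 0 °C
Reagents that add atoms: chlorotri(propan-2-yl)silane, CC(C)[Si](Cl)(C(C)C)C(C)C
Why: Silylation under steric control: the para hydroxyl has two hydrogen neighbours, whereas each flanking hydroxyl sits next to the congested flavan C4, and the C3 alcohol is a hindered secondary one; the bulky silyl chloride should take the para position only.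

Step 5
Reactants: 6 para-O-triisopropylsilyl ether of 5
Product: 7 (2R,3S)-5,7-bis(benzyloxy)-4α-{2,6-bis(benzyloxy)-4-[(triisopropylsilyl)oxy]phenyl}-2-[3,4,5-tris(benzyloxy)phenyl]chroman-3-ol
Conditions: BnBr (2.5 equiv), K2CO3, n-Bu4NI (cat.), acetone, 50 °C
Reagents that add atoms: benzyl bromide, BrCc1ccccc1
Why: Williamson benzylation of the two remaining phenols; carbonate in acetone does not deprotonate the C3 alcohol and is mild enough for the hindered aryl triisopropylsilyl ether to persist.

Step 6
Reactants: 7 para-silyloxy bis(benzyl ether)
Product: 8 3,5-bis(benzyloxy)-4-{(2R,3S)-5,7-bis(benzyloxy)-3-hydroxy-2-[3,4,5-tris(benzyloxy)phenyl]chroman-4α-yl}phenol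
Conditions: n-Bu4NF, THF, 0 °C; aq NH4Cl
Reagents that add atoms: none
Why: Fluoride cleavage of the aryl silyl ether, driven by the Si–F bond; benzyl ethers and the interflavan-type C4–aryl bond are inert to fluoride.

Step 7
Reactants: 9 3,4,5-tris(benzyloxy)benzaldehyde
Product: 10 (E)-3-[3,4,5-tris(benzyloxy)phenyl]prop-2-enal
Conditions: Ph3P=CHCHO (1.2 equiv), toluene, 90 °C
Reagents that add atoms: (triphenylphosphoranylidene)acetaldehyde, O=CC=P(c1ccccc1)(c1ccccc1)c1ccccc1
Why: Wittig two-carbon homologation with a stabilised formyl ylide, which gives the (E)-enal; the product is less electrophilic towards the ylide than 9, so a slight excess of ylide keeps over-homologation low.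

Step 8
Reactants: 8 3,5-bis(benzyloxy)-4-(penta-O-benzylgallocatechin-4α-yl)phenol; 10 (E)-3-[3,4,5-tris(benzyloxy)phenyl]prop-2-enal
Product: 12 (2R,3S)-5,7-bis(benzyloxy)-4α-{5,7-bis(benzyloxy)-2-[3,4,5-tris(benzyloxy)phenyl]-2H-chromen-6-yl}-2-[3,4,5-tris(benzyloxy)phenyl]chroman-3-ol (lower flav-3-ene as both C2' epimers), via ortho-quinone methide dienone 11 (not isolated)
Conditions: PhB(OH)2 (1 equiv), AcOH (cat.), toluene, 90 °C, Dean–Stark, N2, exclusion of light
Reagents that add atoms: none
Why: Boronic acid-templated condensation of a phenol with an enal: the aryl borate delivers the aldehyde carbon to the ortho carbon through a six-membered transition state (1,2- and not 1,4-addition), loss of water gives dienone 11, and thermal disrotatory oxa-6π electrocyclisation forms O1'–C2' and closes ring F. The two ortho carbons of 8 are equivalent, so only the 4→6 skeleton can form, and C2' arises without control, as intended for step 9.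

Step 9
Reactants: 12 lower flav-3-ene (both C2' epimers); 13 bis(pinacolato)diboron
Product: 14 (2R,3S)-5,7-bis(benzyloxy)-4α-{(2S,3S)-5,7-bis(benzyloxy)-3-(4,4,5,5-tetramethyl-1,3,2-dioxaborolan-2-yl)-2-[3,4,5-tris(benzyloxy)phenyl]chroman-6-yl}-2-[3,4,5-tris(benzyloxy)phenyl]chroman-3-ol (boron trans to ring E)
Conditions: CuCl (10 mol %), (R,R)-Ph-BPE (12 mol %), NaOt-Bu (20 mol %), 13 (1.5 equiv), MeOH (3 equiv), THF, 25 °C, 365 nm LED
Reagents that add atoms: none
Why: Proposed new method: the closest known reaction type is the CuCl/bisphosphine-catalysed enantioselective protoboration of styrenes and of racemic 2-substituted 2H-chromenes, used there as a kinetic resolution; new here is that the slow-reacting C2' epimer of 12 is returned to the epimer mixture while the catalyst works, which makes the resolution dynamic. The monovalent copper alkoxide and 13 give the ligated copper boryl (Ph-BPE)Cu–Bpin, which adds syn across C3'=C4' of the closed chromene with boron on C3' and copper on the benzylic C4' (styrene polarity imposed by ring D), and methanol protonates the C4'–Cu bond to regenerate the alkoxide. No ring is closed on this bond-forming path and no ring-opened species lies on it; ring F is opened and reclosed at O1'–C2' only in a side equilibrium of the reactant, in which excited 12 opens by retro-oxa-6π reaction to its valence isomer, the dienone 11 already met in step 8, and recloses thermally by the same disrotatory oxa-6π mode to either C2' epimer. C3' is set by the chiral ligand, which chooses the alkene face. C2' is set by selection: boron can only be delivered anti to ring E, so the ligand-preferred face is open in one C2' epimer and the other must first invert through the ring-opened form, which makes the trans relation of boron and ring E substrate-enforced. Regioselectivity rests on the benzylic stabilisation of copper at C4'; catalyst control over the upper C2, C3 and C4 is expected because the upper unit sits on C6', para to O1' and far from the alkene, so the two epimers behave as near-enantiomers at the reacting site. Epimerisation is kept faster than borylation of the mismatched epimer by light: the 5,7-dialkoxychromene chromophore of 12 is the only one in the flask whose absorption reaches the near UV, the three oxygen donors on ring D stabilise the ring-opened form, and the saturated product 14 has no such chromophore and is configurationally fixed. Methanol is limited to a few equivalents in THF so that the ring-opened form, present only in a small stationary concentration and reclosing unimolecularly, is not intercepted by methoxide or by the copper boryl.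

Step 10
Reactants: 14 C3' pinacolboronate
Product: 15 (2R,3S)-5,7-bis(benzyloxy)-4α-{(2R,3S)-5,7-bis(benzyloxy)-3-hydroxy-2-[3,4,5-tris(benzyloxy)phenyl]chroman-6-yl}-2-[3,4,5-tris(benzyloxy)phenyl]chroman-3-ol
Conditions: NaBO3·4H2O, THF–H2O, rt
Reagents that add atoms: sodium perborate (NaBO3, used as its tetrahydrate), [Na+].[O-]OB=O
Why: Perborate oxidation of a secondary alkylboronate: C3' migrates from boron to oxygen with retention, so the 2',3'-trans relation of 14 is carried over; the reagent is mild enough for the benzyl ethers and the four electron-rich rings.

Step 11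
Reactants: 15 deca-O-benzyl derivative of the target
Product: 16 (2R,3S,4R)-2-(3,4,5-trihydroxyphenyl)-4-[(2R,3S)-3,5,7-trihydroxy-2-(3,4,5-trihydroxyphenyl)chroman-6-yl]chromane-3,5,7-triol
Conditions: H2 (1 atm), Pd(OH)2/C, THF–MeOH–H2O, rt; filtration under Ar, lyophilisation
Reagents that add atoms: none
Why: Hydrogenolysis of the ten aryl benzyl ethers under neutral conditions; at ambient pressure and temperature the cyclic benzylic C–O bonds and the C4–C6' bond should persist, and no stereocentre is involved.

## Compound list

1 | (2R,3R)-dihydromyricetin | Oc1cc(O)c2c(c1)O[C@H](c1cc(O)c(O)c(O)c1)[C@@H](O)C2=O | starting material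
2 | (2R,3R)-5,7-bis(benzyloxy)-3-hydroxy-2-[3,4,5-tris(benzyloxy)phenyl]chroman-4-one | c9ccccc9COc1cc(OCc9ccccc9)c2c(c1)O[C@H](c1cc(OCc9ccccc9)c(OCc9ccccc9)c(OCc9ccccc9)c1)[C@@H](O)C2=O | intermediate
3 | (2R,3S,4R)-5,7-bis(benzyloxy)-2-[3,4,5-tris(benzyloxy)phenyl]chromane-3,4-diol | c9ccccc9COc1cc(OCc9ccccc9)c2c(c1)O[C@H](c1cc(OCc9ccccc9)c(OCc9ccccc9)c(OCc9ccccc9)c1)[C@@H](O)[C@@H]2O | intermediate
4 | phloroglucinol | Oc1cc(O)cc(O)c1 | starting material
5 | penta-O-benzylgallocatechin-(4α→2)-phloroglucinol | c9ccccc9COc1cc(OCc9ccccc9)c2c(c1)O[C@H](c1cc(OCc9ccccc9)c(OCc9ccccc9)c(OCc9ccccc9)c1)[C@@H](O)[C@@H]2c1c(O)cc(O)cc1O | intermediate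
6 | para-O-triisopropylsilyl ether of 5 (flanking hydroxyls free) | c9ccccc9COc1cc(OCc9ccccc9)c2c(c1)O[C@H](c1cc(OCc9ccccc9)c(OCc9ccccc9)c(OCc9ccccc9)c1)[C@@H](O)[C@@H]2c1c(O)cc(O[Si](C(C)C)(C(C)C)C(C)C)cc1O | intermediate
7 | para-silyloxy bis(benzyl ether) (flanking phenols benzylated, C3 hydroxyl free) | c9ccccc9COc1cc(OCc9ccccc9)c2c(c1)O[C@H](c1cc(OCc9ccccc9)c(OCc9ccccc9)c(OCc9ccccc9)c1)[C@@H](O)[C@@H]2c1c(OCc9ccccc9)cc(O[Si](C(C)C)(C(C)C)C(C)C)cc1OCc9ccccc9 | intermediate
8 | 3,5-bis(benzyloxy)-4-(penta-O-benzylgallocatechin-4α-yl)phenol | c9ccccc9COc1cc(OCc9ccccc9)c2c(c1)O[C@H](c1cc(OCc9ccccc9)c(OCc9ccccc9)c(OCc9ccccc9)c1)[C@@H](O)[C@@H]2c1c(OCc9ccccc9)cc(O)cc1OCc9ccccc9 | intermediate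
9 | 3,4,5-tris(benzyloxy)benzaldehyde | O=Cc1cc(OCc2ccccc2)c(OCc2ccccc2)c(OCc2ccccc2)c1 | starting material
10 | (E)-3-[3,4,5-tris(benzyloxy)phenyl]prop-2-enal | O=C/C=C/c1cc(OCc2ccccc2)c(OCc2ccccc2)c(OCc2ccccc2)c1 | intermediate
11 | ortho-quinone methide dienone, formed and consumed in step 8 without isolation (ring D as cyclohexa-2,4-dienone with C8a'=O and an exocyclic C4a'=C4'–C3'=C2'–ring E diene) | c9ccccc9COc1cc(OCc9ccccc9)c2c(c1)O[C@H](c1cc(OCc9ccccc9)c(OCc9ccccc9)c(OCc9ccccc9)c1)[C@@H](O)[C@@H]2C1=C(OCc9ccccc9)/C(=C/C=C/c3cc(OCc9ccccc9)c(OCc9ccccc9)c(OCc9ccccc9)c3)C(=O)C=C1OCc9ccccc9 | intermediate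
12 | lower flav-3-ene: upper unit joined 4α→6' to 5',7'-bis(benzyloxy)-2'-[3,4,5-tris(benzyloxy)phenyl]-2'H-chromene, both C2' epimers | c9ccccc9COc1cc(OCc9ccccc9)c2c(c1)O[C@H](c1cc(OCc9ccccc9)c(OCc9ccccc9)c(OCc9ccccc9)c1)[C@@H](O)[C@@H]2c1c(OCc9ccccc9)cc2c(c1OCc9ccccc9)C=CC(c1cc(OCc9ccccc9)c(OCc9ccccc9)c(OCc9ccccc9)c1)O2 | intermediate
13 | bis(pinacolato)diboron | CC1(C)OB(B2OC(C)(C)C(C)(C)O2)OC1(C)C | starting material
14 | C3' pinacolboronate, 2',3'-trans ((2'S,3'S) by the sequence rule, same spatial arrangement as the alcohol) | c9ccccc9COc1cc(OCc9ccccc9)c2c(c1)O[C@H](c1cc(OCc9ccccc9)c(OCc9ccccc9)c(OCc9ccccc9)c1)[C@@H](O)[C@@H]2c1c(OCc9ccccc9)cc2c(c1OCc9ccccc9)C[C@H](B3OC(C)(C)C(C)(C)O3)[C@@H](c1cc(OCc9ccccc9)c(OCc9ccccc9)c(OCc9ccccc9)c1)O2 | intermediate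
15 | deca-O-benzyl derivative of the target (C3 and C3' hydroxyls free) | c9ccccc9COc1cc(OCc9ccccc9)c2c(c1)O[C@H](c1cc(OCc9ccccc9)c(OCc9ccccc9)c(OCc9ccccc9)c1)[C@@H](O)[C@@H]2c1c(OCc9ccccc9)cc2c(c1OCc9ccccc9)C[C@H](O)[C@@H](c1cc(OCc9ccccc9)c(OCc9ccccc9)c(OCc9ccccc9)c1)O2 | intermediate
16 | (2R,3S,4R)-2-(3,4,5-trihydroxyphenyl)-4-[(2R,3S)-3,5,7-trihydroxy-2-(3,4,5-trihydroxyphenyl)chroman-6-yl]chromane-3,5,7-triol | Oc1cc(O)c2c(c1)O[C@H](c1cc(O)c(O)c(O)c1)[C@@H](O)[C@@H]2c1c(O)cc2c(c1O)C[C@H](O)[C@@H](c1cc(O)c(O)c(O)c1)O2 | target

## Step count and least certain steps

Total step count: 11. Longest linear sequence: 10 steps (steps 1–6 and 8–11 from 1); the aldehyde branch joins after step 7.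

**Step 9 (key step).** Three processes are most likely to fail:

- Ring opening and reclosure may not keep pace with borylation of the mismatched epimer, so the C2' diastereomeric boronate would accumulate. Photoisomerisation of the ring-opened form about its exocyclic double bond to a slowly reclosing geometry would have the same effect.
- The ring-opened form may be consumed by conjugate addition of the copper boryl or of methoxide.
- The near-UV light may degrade the copper–phosphine catalyst, or the benzyloxy group on C5' may slow insertion at the neighbouring C4'.

Fallback with known chemistry, from 12 back to 14: the light is left out and the copper protoboration is run as the known kinetic resolution. The matched epimer of 12 should be converted into 14. The unreacted (2'R) epimer of the chromene F1 is separated by chromatography (alkene from boronate). In a separate flask, without catalyst, it is re-equilibrated to the epimer mixture 12 by irradiation at 365 nm in THF, which is the known photochromic opening and thermal reclosure of 2H-chromenes. It is then resubmitted, and a few cycles should move most of the material to 14.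

**Step 8.** Possible failures are conjugate Friedel–Crafts addition of the phenol to the enal in place of the templated 1,2-condensation, acid-induced disproportionation of the flav-3-ene, or slow acid cleavage of the C4–C6' bond at 90 °C.

Fallback, from 8 back to 12, under non-acidic conditions:

- Casnati–Skattebøl ortho-formylation of 8 (MgCl2, Et3N, paraformaldehyde, THF, reflux) gives the salicylaldehyde F2.
- Aldehyde 9 is converted by boron-Wittig olefination (bis[(pinacolato)boryl]methane, lithium 2,2,6,6-tetramethylpiperidide, THF, −78 °C) into the (E)-alkenyl pinacolboronate F3.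
- The ester of F3 is exchanged with diethanolamine and hydrolysed to the (E)-alkenylboronic acid F4.
- F2 and F4 with catalytic dibenzylamine in dioxane at 80–90 °C give 12. The sequence is a Petasis borono-Mannich reaction, loss of the amine to the same dienone 11, and oxa-6π closure.

**Step 4.** Silylation may not be confined to the para hydroxyl, or the silyl group may be lost or transferred under the carbonate conditions of step 5. Either would give regioisomeric benzyl ethers and, after step 8, the 4→8 skeleton.

Fallback, from 3 back to 7: the differentiation is built into the nucleophile. Commercial 3,5-bis(benzyloxy)phenol is silylated (TIPSCl, imidazole) to [3,5-bis(benzyloxy)phenoxy]tri(propan-2-yl)silane F5. F5 replaces 4 in the coupling with 3 (BF3·OEt2 cat., CH2Cl2, −40 °C). Attack at the carbon between the two benzyloxy groups, para to the silyloxy group and the only position not shielded by it, should give 7 directly, in place of steps 3–5.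

**Step 3.** Facial selectivity at C4 may be incomplete (3,4-cis epimer), phloroglucinol may be alkylated twice, or acid-mediated re-ionisation may scramble the product.

## Further compounds

F1 | step 9 | mismatched (2'R) epimer of chromene 12 | c9ccccc9COc1cc(OCc9ccccc9)c2c(c1)O[C@H](c1cc(OCc9ccccc9)c(OCc9ccccc9)c(OCc9ccccc9)c1)[C@@H](O)[C@@H]2c1c(OCc9ccccc9)cc2c(c1OCc9ccccc9)C=C[C@H](c1cc(OCc9ccccc9)c(OCc9ccccc9)c(OCc9ccccc9)c1)O2
F2 | step 8 | 2,4-bis(benzyloxy)-6-hydroxy-3-(penta-O-benzylgallocatechin-4α-yl)benzaldehyde (salicylaldehyde from 8) | c9ccccc9COc1cc(OCc9ccccc9)c2c(c1)O[C@H](c1cc(OCc9ccccc9)c(OCc9ccccc9)c(OCc9ccccc9)c1)[C@@H](O)[C@@H]2c1c(OCc9ccccc9)cc(O)c(C=O)c1OCc9ccccc9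
F3 | step 8 | (E)-4,4,5,5-tetramethyl-2-{2-[3,4,5-tris(benzyloxy)phenyl]ethenyl}-1,3,2-dioxaborolane | CC1(C)OB(/C=C/c2cc(OCc3ccccc3)c(OCc3ccccc3)c(OCc3ccccc3)c2)OC1(C)C
F4 | step 8 | (E)-{2-[3,4,5-tris(benzyloxy)phenyl]ethenyl}boronic acid | OB(O)/C=C/c1cc(OCc2ccccc2)c(OCc2ccccc2)c(OCc2ccccc2)c1
F5 | step 4 | [3,5-bis(benzyloxy)phenoxy]tri(propan-2-yl)silane | CC(C)[Si](Oc1cc(OCc2ccccc2)cc(OCc2ccccc2)c1)(C(C)C)C(C)C
A1 | alternative 1 | 3,5-bis(benzyloxy)phenyl propargyl ether with ring B on the carbinol carbon and C6' of hexa-O-benzylgallocatechin on the alkyne terminus | c9ccccc9COc1cc(OCc9ccccc9)cc(c1)O[C@H](c1cc(OCc9ccccc9)c(OCc9ccccc9)c(OCc9ccccc9)c1)C#Cc1c(OCc9ccccc9)cc2c(c1OCc9ccccc9)C[C@H](OCc9ccccc9)[C@@H](c1cc(OCc9ccccc9)c(OCc9ccccc9)c(OCc9ccccc9)c1)O2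
A2 | alternative 1 | benzylated 2,4-diaryl-2H-chromene (upper flav-3-ene) with C2 set | c9ccccc9COc1cc(OCc9ccccc9)c2c(c1)O[C@H](c1cc(OCc9ccccc9)c(OCc9ccccc9)c(OCc9ccccc9)c1)C=C2c1c(OCc9ccccc9)cc2c(c1OCc9ccccc9)C[C@H](OCc9ccccc9)[C@@H](c1cc(OCc9ccccc9)c(OCc9ccccc9)c(OCc9ccccc9)c1)O2
A3 | alternative 2 | benzylated upper unit on a ring D carrying a 1-[3,4,5-tris(benzyloxy)phenyl]vinyl ether on O1' and an allyl group on C4a' | c9ccccc9COc1cc(OCc9ccccc9)c2c(c1)O[C@H](c1cc(OCc9ccccc9)c(OCc9ccccc9)c(OCc9ccccc9)c1)[C@@H](OCc9ccccc9)[C@@H]2c1c(OCc9ccccc9)cc(OC(=C)c3cc(OCc9ccccc9)c(OCc9ccccc9)c(OCc9ccccc9)c3)c(CC=C)c1OCc9ccccc9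
A4 | alternative 2 | benzylated upper unit fused through ring D to a lower 2-aryl-4H-chromene | c9ccccc9COc1cc(OCc9ccccc9)c2c(c1)O[C@H](c1cc(OCc9ccccc9)c(OCc9ccccc9)c(OCc9ccccc9)c1)[C@@H](OCc9ccccc9)[C@@H]2c1c(OCc9ccccc9)cc2c(c1OCc9ccccc9)CC=C(c1cc(OCc9ccccc9)c(OCc9ccccc9)c(OCc9ccccc9)c1)O2
A5 | alternative 3 | benzylated upper 2-aryl-4H-chromene with C4 set, carrying the benzylated lower unit on C4 | c9ccccc9COc1cc(OCc9ccccc9)c2c(c1)OC(c1cc(OCc9ccccc9)c(OCc9ccccc9)c(OCc9ccccc9)c1)=C[C@@H]2c1c(OCc9ccccc9)cc2c(c1OCc9ccccc9)C[C@H](OCc9ccccc9)[C@@H](c1cc(OCc9ccccc9)c(OCc9ccccc9)c(OCc9ccccc9)c1)O2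
A6 | alternative 3 | benzylated dimer with free C3 hydroxyl | c9ccccc9COc1cc(OCc9ccccc9)c2c(c1)O[C@H](c1cc(OCc9ccccc9)c(OCc9ccccc9)c(OCc9ccccc9)c1)[C@@H](O)[C@@H]2c1c(OCc9ccccc9)cc2c(c1OCc9ccccc9)C[C@H](OCc9ccccc9)[C@@H](c1cc(OCc9ccccc9)c(OCc9ccccc9)c(OCc9ccccc9)c1)O2
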